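**Plan**

Numbering: heptane chain C1–C7, with ring A (4-hydroxyphenyl) on C1, acetoxy on C3, hydroxy on C5 and ring B (4-hydroxyphenyl) on C7. The target is (3R,5R), the 3,5-anti series.
Retrosynthesis: remove three O-benzyl groups. Then cut C2–C3 to a ring A homobenzylic zinc reagent (C1–C2) and the C3 aldehyde of a C3–C7 fragment. Then cut C6–C7 to methyl acetoacetate (C3–C6) and a ring B benzylic chloride (C7).
Enabling feature: C3 carries O–C(=O)CH3, which is what acetyl bromide leaves on an aldehyde carbon. The resulting C3(Br)(OAc) unit gives an oxygen-stabilised C3 radical, so one nickel-catalysed event forms C2–C3, sets C3 and places the acetyl group on O3 rather than O5.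
Forward order: C6–C7 by dianion alkylation, hydrogenation of the C5 ketone, benzylation of O5, ester to C3 aldehyde, union with the C1–C2/ring A piece, global hydrogenolysis. No ring is formed.
Stereochemistry: C5 (R) comes from a Noyori hydrogenation with (R)-BINAP. C3 (R) comes from the chiral bis(oxazoline) ligand on nickel in a stereoconvergent radical coupling. The parent anti diol is C2-symmetric, so an O3-to-O5 acetyl shift is degenerate.

Key step: step 7

Assumption: the sense of induction of the nickel catalyst at C3 is established by a trial run. Ph-BOX, 2,2'-(propane-2,2-diyl)bis(4-phenyl-4,5-dihydro-1,3-oxazole), is defined as whichever of its two equally available enantiomers sets C3 as R.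

**Route**

Step 1
Reactants: 1 methyl acetoacetate; 2 4-(benzyloxy)benzyl chloride
Product: 4 methyl 5-[4-(benzyloxy)phenyl]-3-oxopentanoate, via acetoacetate dianion 3 (not isolated)
Conditions: NaH (1.1 equiv), THF, 0 °C; n-BuLi (1.05 equiv), 0 °C; then 2, 0 °C to rt; aq. HCl
Reagents that add atoms: none
Why: Huckin–Weiler gamma-alkylation: in the dianion the terminal carbanion, formed last, is the most nucleophilic site and displaces the benzylic chloride by SN2, which makes C6–C7 and leaves the 1,3-dicarbonyl unit (future C3–C5) intact.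

Step 2
Reactants: 4 methyl 5-[4-(benzyloxy)phenyl]-3-oxopentanoate
Product: 5 methyl (R)-5-[4-(benzyloxy)phenyl]-3-hydroxypentanoate
Conditions: H2 (10 bar), RuCl2[(R)-BINAP] (0.5 mol %), MeOH, 50 °C
Reagents that add atoms: none
Why: Noyori asymmetric hydrogenation of a beta-keto ester: the ester carbonyl chelates ruthenium, the (R)-BINAP ligand exposes one ketone face to hydride and should set C5 as R (the same sense as methyl acetoacetate to methyl (R)-3-hydroxybutanoate, the ranking O > CH2CO2Me > alkyl being unchanged), and this homogeneous catalyst does not hydrogenolyse the aryl benzyl ether.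

Step 3
Reactants: 5 methyl (R)-5-[4-(benzyloxy)phenyl]-3-hydroxypentanoate
Product: 6 methyl (R)-3-(benzyloxy)-5-[4-(benzyloxy)phenyl]pentanoate
Conditions: BnOC(=NH)CCl3 (1.5 equiv), TfOH (5 mol %), cyclohexane–CH2Cl2, 0 °C to rt
Reagents that add atoms: benzyl 2,2,2-trichloroacetimidate, ClC(Cl)(Cl)C(=N)OCc1ccccc1
Why: Acid-catalysed O-alkylation with a benzyl trichloroacetimidate: the protonated imidate transfers benzyl to O5 without base, so retro-aldol cleavage and E1cB elimination of the beta-hydroxy ester are avoided and the C5–O bond, hence the R configuration, is untouched.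

Step 4
Reactants: 6 methyl (R)-3-(benzyloxy)-5-[4-(benzyloxy)phenyl]pentanoate
Product: 7 (R)-3-(benzyloxy)-5-[4-(benzyloxy)phenyl]pentanal
Conditions: i-Bu2AlH (1.1 equiv), toluene, −78 °C; aq. potassium sodium tartrate
Reagents that add atoms: none
Why: Partial reduction of an ester with i-Bu2AlH: at −78 °C the tetrahedral aluminium hemiacetal persists until the quench, so the C3 aldehyde is released only after the hydride is destroyed, and both benzyl ethers are inert.

Step 5
Reactants: 8 2-[4-(benzyloxy)phenyl]ethanol
Product: 9 1-(benzyloxy)-4-(2-iodoethyl)benzene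
Conditions: I2, PPh3, imidazole, CH2Cl2, 0 °C to rt
Reagents that add atoms: iodine, II
Why: Appel-type iodination: the alcohol attacks the iodophosphonium salt and iodide displaces triphenylphosphine oxide from the primary carbon by SN2, the aryl benzyl ether being inert.

Step 6
Reactants: 9 1-(benzyloxy)-4-(2-iodoethyl)benzene
Product: 10 2-[4-(benzyloxy)phenyl]ethylzinc iodide
Conditions: Zn dust (1.5 equiv, activated with 1,2-dibromoethane and Me3SiCl, 3 mol % each), THF, 40 °C; solution decanted, titrated and used as such
Reagents that add atoms: zinc, [Zn]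
Why: Direct insertion of activated zinc into a primary C–I bond, a standard route to functionalised alkylzinc iodides, reverses the polarity of C2 from acceptor to donor and tolerates the benzyl ether.

Step 7
Reactants: 7 (R)-3-(benzyloxy)-5-[4-(benzyloxy)phenyl]pentanal; 10 2-[4-(benzyloxy)phenyl]ethylzinc iodide
Product: 12 (3R,5R)-5-(benzyloxy)-1,7-bis[4-(benzyloxy)phenyl]heptan-3-yl acetate, via 1-bromoalkyl acetate 11 (not isolated)
Conditions: AcBr (1.05 equiv), ZnBr2 (1 mol %), CH2Cl2, −20 to 0 °C, volatiles removed in vacuo; crude 11 in THF, NiBr2·diglyme (10 mol %), Ph-BOX (13 mol %, the enantiomer that gives 12), 10 (1.5 equiv), THF, −20 °C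
Reagents that add atoms: acetyl bromide, CC(=O)Br
Why: Proposed new method: acetyl bromide adds across the C3 aldehyde (known 1-bromoalkyl ester formation) to give both C3 epimers of 11; a monovalent nickel–bis(oxazoline) species abstracts the bromine of the weak C3–Br bond to leave one planar C3 radical stabilised by the acetoxy oxygen, 10 hands C2 to divalent nickel by transmetalation, the radical is captured to give a trivalent dialkylnickel, and reductive elimination forms C2–C3. The closest known reaction types are the nickel/bis(oxazoline)-catalysed enantioconvergent alkyl–alkyl coupling of racemic 1-bromoalkyl esters with alkylnickel species generated from olefins and hydrosilanes, and the enantioconvergent Negishi alkylation of other alpha-heteroatom-substituted alkyl radicals with alkylzinc halides; new are the pairing of a 1-bromoalkyl acetate with a preformed alkylzinc iodide and the use on a substrate that already holds a stereocentre. No ring is closed. The new C3 stereocentre should be set as R by the chiral ligand on nickel, with the acetate carbonyl as a second binding point that fixes the radical face, so that both epimers of 11 converge on the 3,5-anti product, while C5 is not touched and stays R. The step needs cross-coupling over homocoupling, secured by the two unlike entry channels (halogen abstraction only at the oxygen-activated C3–Br, transmetalation only for 10), and it needs the catalysed path to outrun direct substitution of 11 by 10 and beta-hydride loss from the homobenzylic nickel alkyl, which the low temperature, the removal of excess acetyl bromide and the rigid bidentate ligand favour. The same event leaves the acetyl group on O3 only, because O5 is masked as a benzyl ether, and acetate, benzyl ethers and aryl ethers are inert to alkylzinc iodides.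

Step 8
Reactants: 12 (3R,5R)-5-(benzyloxy)-1,7-bis[4-(benzyloxy)phenyl]heptan-3-yl acetate
Product: 13 (3R,5R)-5-hydroxy-1,7-bis(4-hydroxyphenyl)heptan-3-yl acetate
Conditions: H2 (1 atm), 10% Pd/C, EtOAc–EtOH, rt
Reagents that add atoms: none
Why: Heterogeneous catalytic hydrogenolysis cleaves the three benzylic O–CH2Ph bonds while the non-benzylic C3–O and C5–O bonds, the acetate and both stereocentres are untouched, and an O3-to-O5 acetyl shift would be degenerate because the parent anti diol is C2-symmetric.

**Compound list**

1 | methyl acetoacetate | CC(=O)CC(=O)OC | starting material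
2 | 4-(benzyloxy)benzyl chloride | ClCc1ccc(OCc2ccccc2)cc1 | starting material
3 | sodium lithium dianion of methyl acetoacetate | [Na+].[Li+].[CH2-]C(=O)[CH-]C(=O)OC | intermediate
4 | methyl 5-[4-(benzyloxy)phenyl]-3-oxopentanoate | COC(=O)CC(=O)CCc1ccc(OCc2ccccc2)cc1 | intermediate
5 | methyl (R)-5-[4-(benzyloxy)phenyl]-3-hydroxypentanoate | COC(=O)C[C@H](O)CCc1ccc(OCc2ccccc2)cc1 | intermediate
6 | methyl (R)-3-(benzyloxy)-5-[4-(benzyloxy)phenyl]pentanoate | COC(=O)C[C@H](OCc1ccccc1)CCc1ccc(OCc2ccccc2)cc1 | intermediate
7 | (R)-3-(benzyloxy)-5-[4-(benzyloxy)phenyl]pentanal | O=CC[C@H](OCc1ccccc1)CCc1ccc(OCc2ccccc2)cc1 | intermediate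
8 | 2-[4-(benzyloxy)phenyl]ethanol | OCCc1ccc(OCc2ccccc2)cc1 | starting material
9 | 1-(benzyloxy)-4-(2-iodoethyl)benzene | ICCc1ccc(OCc2ccccc2)cc1 | intermediate
10 | 2-[4-(benzyloxy)phenyl]ethylzinc iodide | I[Zn]CCc1ccc(OCc2ccccc2)cc1 | intermediate
11 | (3R)-3-(benzyloxy)-5-[4-(benzyloxy)phenyl]-1-bromopentyl acetate, both epimers at the bromine-bearing carbon (C3 of the heptane numbering) | CC(=O)OC(Br)C[C@H](OCc1ccccc1)CCc1ccc(OCc2ccccc2)cc1 | intermediate
12 | (3R,5R)-5-(benzyloxy)-1,7-bis[4-(benzyloxy)phenyl]heptan-3-yl acetate | CC(=O)O[C@H](CCc1ccc(OCc2ccccc2)cc1)C[C@H](OCc1ccccc1)CCc1ccc(OCc2ccccc2)cc1 | intermediate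
13 | (3R,5R)-5-hydroxy-1,7-bis(4-hydroxyphenyl)heptan-3-yl acetate | CC(=O)O[C@H](CCc1ccc(O)cc1)C[C@H](O)CCc1ccc(O)cc1 | target

**Step count**

Total steps: 8. Longest linear sequence: 6 steps (1, 2, 3, 4, 7, 8).

**Steps most likely to fail**

Step 7.
- Several processes may interfere:
  - beta-elimination of benzyl alcohol, or benzyl ether cleavage, while acetyl bromide adds;
  - direct, ligand-free substitution of the bromide by the zinc reagent, which would erase facial control;
  - weak catalyst control against the resident C5 centre;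
  - beta-hydride loss or chain walking of the homobenzylic nickel alkyl;
  - 1,5-hydrogen transfer from the O5 benzylic CH2 to the C3 radical.
- The fallback uses known chemistry, sets out from aldehyde 7 and iodide 9, and comes back at 12.
- Magnesium insertion into 9 (Mg, Et2O) gives 2-[4-(benzyloxy)phenyl]ethylmagnesium iodide F1.
- F1 adds to 7 (THF, −78 °C) to give the C3-epimeric carbinols (5R)-5-(benzyloxy)-1,7-bis[4-(benzyloxy)phenyl]heptan-3-ol F2.
- Dess–Martin oxidation removes the unselective centre and gives (R)-5-(benzyloxy)-1,7-bis[4-(benzyloxy)phenyl]heptan-3-one F3.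
- SmI2 and MeOH in THF effect an alkoxy-directed ketyl reduction in which samarium is held by the O5 benzyl ether. This should give the 3,5-anti alcohol (3R,5R)-5-(benzyloxy)-1,7-bis[4-(benzyloxy)phenyl]heptan-3-ol F4.
- Ac2O, pyridine and DMAP convert F4 into 12.

Step 3.
- Acid-induced C-benzylation of the electron-rich ring B, stalled conversion of the hindered secondary alcohol, or loss of the C5 oxygen by elimination may occur.
- The fallback sets out from 5, comes back at 7, and bypasses steps 3 and 4.
- LiAlH4 in THF gives (R)-5-[4-(benzyloxy)phenyl]pentane-1,3-diol F5.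
- PhCH(OMe)2 with catalytic camphorsulfonic acid gives the 2,4-cis acetal (2S,4R)-4-{2-[4-(benzyloxy)phenyl]ethyl}-2-phenyl-1,3-dioxane F6.
- i-Bu2AlH in CH2Cl2 at 0 °C binds the less hindered primary oxygen and opens the acetal regioselectively to (R)-3-(benzyloxy)-5-[4-(benzyloxy)phenyl]pentan-1-ol F7.
- Parikh–Doering oxidation (SO3·pyridine, DMSO, Et3N) gives 7.

Step 4.
- Collapse of the aluminium hemiacetal before the quench would lead to over-reduction. Elimination of benzyl alcohol from the beta-benzyloxy aldehyde during work-up is also possible.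
- The fallback sets out from 6 and comes back at 7.
- MeNH(OMe)·HCl and i-PrMgCl in THF at −20 °C give the Weinreb amide (R)-3-(benzyloxy)-5-[4-(benzyloxy)phenyl]-N-methoxy-N-methylpentanamide F8.
- The five-membered metal chelate of F8 stops hydride addition (LiAlH4, THF, −78 °C) at the aldehyde level and releases 7 on a buffered quench.

**Further compounds**

F1 | step 7 | 2-[4-(benzyloxy)phenyl]ethylmagnesium iodide | I[Mg]CCc1ccc(OCc2ccccc2)cc1
F2 | step 7 | (5R)-5-(benzyloxy)-1,7-bis[4-(benzyloxy)phenyl]heptan-3-ol, both C3 epimers | OC(CCc1ccc(OCc2ccccc2)cc1)C[C@H](OCc1ccccc1)CCc1ccc(OCc2ccccc2)cc1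
F3 | step 7 | (R)-5-(benzyloxy)-1,7-bis[4-(benzyloxy)phenyl]heptan-3-one | O=C(CCc1ccc(OCc2ccccc2)cc1)C[C@H](OCc1ccccc1)CCc1ccc(OCc2ccccc2)cc1
F4 | step 7 | (3R,5R)-5-(benzyloxy)-1,7-bis[4-(benzyloxy)phenyl]heptan-3-ol | O[C@H](CCc1ccc(OCc2ccccc2)cc1)C[C@H](OCc1ccccc1)CCc1ccc(OCc2ccccc2)cc1
F5 | step 3 | (R)-5-[4-(benzyloxy)phenyl]pentane-1,3-diol | OCC[C@H](O)CCc1ccc(OCc2ccccc2)cc1
F6 | step 3 | (2S,4R)-4-{2-[4-(benzyloxy)phenyl]ethyl}-2-phenyl-1,3-dioxane | [C@H]1(c2ccccc2)OCC[C@@H](CCc2ccc(OCc3ccccc3)cc2)O1
F7 | step 3 | (R)-3-(benzyloxy)-5-[4-(benzyloxy)phenyl]pentan-1-ol | OCC[C@H](OCc1ccccc1)CCc1ccc(OCc2ccccc2)cc1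
F8 | step 4 | (R)-3-(benzyloxy)-5-[4-(benzyloxy)phenyl]-N-methoxy-N-methylpentanamide | CON(C)C(=O)C[C@H](OCc1ccccc1)CCc1ccc(OCc2ccccc2)cc1
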